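Atoms are numbered as in the tetralone (ring A benzo, ring B C1–C4; C1′ is the aroyl carbonyl on ring C; ring D is the pyranone). Ring B is closed from an open-chain precursor by a [3+3] union in which C1–C2 and C4–C4a are formed in one operation. The precursor is enol ester 15: the carboxyl carbon C1 of ring A sits on the Z-enol oxygen of the C1′ ketone. Deprotonation at C2 triggers a 1,5 O→C acyl shift; the enolate thereby released at C4 is arylated at C4a (ortho bromide) under palladium catalysis. The step exploits the C1′ ketone next to C4 and the ortho C1/C4a pair of ring A; C3 derives from (R)-mevalonolactone.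

Key step: step 10

Remark: compounds 1, 3, 10 and 18 and all reagents are taken as commercial.
Remark: C4 is an enolisable α-aryl ketone centre; the epimer with the aroyl group trans to the C3 methyl group (as in 24) is assumed to be the thermodynamic one.

Step 1
Reactants: 1 (R)-mevalonolactone
Product: 2 (4R)-4-[(benzyloxy)methoxy]-4-methyloxan-2-one
Conditions: BnOCH2Cl, i-Pr2NEt, Bu4NI (cat.), CH2Cl2, 40 °C
Reagents that add atoms: benzyl chloromethyl ether ClCOCc1ccccc1
Why: Williamson-type O-alkylation of the tertiary alcohol by the strongly electrophilic α-chloro ether under a hindered amine base should leave the stereocentre untouched, and the acetal ether is chosen because the final hydrogenolysis removes it.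

Step 2
Reactants: 3 5-chlororesorcinol
Product: 4 1,3-bis(benzyloxy)-5-chlorobenzene
Conditions: BnBr, K2CO3, DMF, 60 °C
Reagents that add atoms: benzyl bromide BrCc1ccccc1
Why: Williamson ether synthesis on both phenols should proceed cleanly, the chloride being inert.

Step 3
Reactants: 4 1,3-bis(benzyloxy)-5-chlorobenzene
Product: 5 1,5-bis(benzyloxy)-2-bromo-3-chlorobenzene
Conditions: NBS, MeCN, 0 °C to rt
Reagents that add atoms: N-bromosuccinimide O=C1CCC(=O)N1Br
Why: Electrophilic aromatic bromination should occur para to one benzyloxy group and ortho to the other (next to chlorine), the position between the two ether groups being more hindered.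

Step 4
Reactants: 5 1,5-bis(benzyloxy)-2-bromo-3-chlorobenzene; 2 (4R)-4-[(benzyloxy)methoxy]-4-methyloxan-2-one
Product: 7 (3R)-1-[2,4-bis(benzyloxy)-6-chlorophenyl]-3-[(benzyloxy)methoxy]-5-hydroxy-3-methylpentan-1-one, via aryllithium 6 (not isolated)
Conditions: 5, n-BuLi, THF, −78 °C; then 2, −78 °C; AcOH quench
Reagents that add atoms: none
Why: Bromine–lithium exchange (faster than chlorine exchange at −78 °C) gives an aryllithium that should add once to the lactone carbonyl, as in C-aryl glycoside syntheses from protected gluconolactones, because the tetrahedral lithium lactolate survives until the quench; the stereocentre is remote and unchanged.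

Step 5
Reactants: 7 (3R)-1-[2,4-bis(benzyloxy)-6-chlorophenyl]-3-[(benzyloxy)methoxy]-5-hydroxy-3-methylpentan-1-one
Product: 8 (3S)-5-[2,4-bis(benzyloxy)-6-chlorophenyl]-3-[(benzyloxy)methoxy]-3-methyl-5-oxopentanoic acid
Conditions: TEMPO (cat.), PhI(OAc)2, MeCN–H2O, rt
Reagents that add atoms: water O
Why: Oxoammonium (TEMPO) oxidation of the primary alcohol through the aldehyde hydrate should give the acid without touching ketone, ethers or acetal (the descriptor changes by priority only, not the geometry).

Step 6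
Reactants: 8 (3S)-5-[2,4-bis(benzyloxy)-6-chlorophenyl]-3-[(benzyloxy)methoxy]-3-methyl-5-oxopentanoic acid
Product: 9 benzyl (3S)-5-[2,4-bis(benzyloxy)-6-chlorophenyl]-3-[(benzyloxy)methoxy]-3-methyl-5-oxopentanoate
Conditions: BnBr, Cs2CO3, DMF, rt
Reagents that add atoms: benzyl bromide BrCc1ccccc1
Why: O-Alkylation of the caesium carboxylate should be much faster than any enolate alkylation under carbonate base, and the benzyl ester later serves as a traceless activating group for C2.

Step 7
Reactants: 10 1,3-bis(benzyloxy)-5-bromobenzene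
Product: 11 2,4-bis(benzyloxy)-6-bromobenzaldehyde
Conditions: POCl3, DMF, 80 °C; then H2O
Reagents that add atoms: N,N-dimethylformamide CN(C)C=O; water O
Why: Vilsmeier–Haack formylation should take place para to one benzyloxy group and ortho to the other, next to bromine, as known for the dimethoxy analogue.

Step 8
Reactants: 11 2,4-bis(benzyloxy)-6-bromobenzaldehyde
Product: 12 2,4-bis(benzyloxy)-6-bromobenzoic acid
Conditions: NaClO2, NaH2PO4, 2-methyl-2-butene, t-BuOH–H2O, rt
Reagents that add atoms: sodium chlorite [Na+].[O-]Cl=O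
Why: Pinnick oxidation should convert the hindered, electron-rich aldehyde into the acid while the alkene scavenger protects the ring from hypochlorous acid.

Step 9
Reactants: 12 2,4-bis(benzyloxy)-6-bromobenzoic acid; 9 benzyl (3S)-5-[2,4-bis(benzyloxy)-6-chlorophenyl]-3-[(benzyloxy)methoxy]-3-methyl-5-oxopentanoate
Product: 15 benzyl (3R,4Z)-5-[2,4-bis(benzyloxy)-6-bromobenzoyloxy]-5-[2,4-bis(benzyloxy)-6-chlorophenyl]-3-[(benzyloxy)methoxy]-3-methylpent-4-enoate, via acid chloride 13 (not isolated), via potassium Z-enolate 14 (not isolated)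
Conditions: 12, (COCl)2, DMF (cat.), CH2Cl2, 0 °C to rt, evaporate; 9, KN(SiMe3)2 (1.05 equiv), THF–DMPU, −78 °C; then 13, −78 to −40 °C
Reagents that add atoms: none
Why: The ketone α-protons are several pKa units more acidic than the ester α-protons, the aryl ketone should give the Z-enolate, and the dissociated potassium enolate should be acylated at oxygen by the hindered aroyl chloride (enolate O-acylation), which places C1 cis to the C3 side chain.

Step 10
Reactants: 15 benzyl (3R,4Z)-5-[2,4-bis(benzyloxy)-6-bromobenzoyloxy]-5-[2,4-bis(benzyloxy)-6-chlorophenyl]-3-[(benzyloxy)methoxy]-3-methylpent-4-enoate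
Product: 17 benzyl 6,8-bis(benzyloxy)-4-[2,4-bis(benzyloxy)-6-chlorobenzoyl]-3-[(benzyloxy)methoxy]-1-hydroxy-3-methyl-3,4-dihydronaphthalene-2-carboxylate, via β-keto ester 16 (not isolated)
Conditions: LiN(SiMe3)2 (2.3 equiv), Pd2(dba)3 (2.5 mol%), Xantphos (6 mol%), THF, −78 to 0 °C, then 50 °C; AcOH quench at −78 °C
Reagents that add atoms: none
Why: LiN(SiMe3)2 removes the only acidic proton of 15 (C2–H, α to the benzyl ester) and the ester enolate adds to the enol-ester carbonyl C1 through a six-membered cyclic transition state that the Z geometry makes accessible, so that collapse of the tetrahedral intermediate forms C1–C2 and releases the C1′ enolate, a Baker–Venkataraman-type 1,5 O→C acyl transfer (intramolecular Claisen condensation with an enol ester as acyl donor). After proton transfer to the more acidic β-keto ester the second equivalent of base regenerates the C4 enolate, zerovalent palladium inserts into the C4a–Br bond (activated by the ortho acyl group and far more reactive than the ring-C chloride towards the Xantphos catalyst), and C–C reductive elimination from the arylpalladium enolate forms C4–C4a, a Buchwald–Hartwig–Miura ketone α-arylation. Ring B is thus closed in a 6-exo sense at C4 (enolate carbon attacking the ortho position of the tethered arene), the acyl shift having first assembled the tether without closing a ring of the product. C3 is carried over unchanged from 1, and C4, an enolisable α-aryl ketone centre, should be set under thermodynamic control by proton exchange in the small excess of base: the aroyl group takes the pseudoaxial position (no peri strain to H5), anti to the axial C3 methyl group and gauche to the smaller C3 oxygen substituent. The step needs acylation at C2 rather than C4 and C- rather than O-arylation: the first is secured because the ketone is masked as the very enol ester that delivers C1, the second by the six-membered ring size of the C-arylation (O-arylation would need an eight-membered ring). Loss of the C3 alkoxy group by β-elimination is held back by running the acyl shift cold, by the poor leaving-group ability of the acetal oxygen and by the near-stoichiometric amount of base.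

Step 11
Reactants: 18 4-hydroxy-6-methyl-2H-pyran-2-one
Product: 19 4-(benzyloxy)-6-methyl-2H-pyran-2-one
Conditions: BnBr, K2CO3, DMF, rt
Reagents that add atoms: benzyl bromide BrCc1ccccc1
Why: O-Alkylation of the vinylogous acid at the 4-oxygen (Williamson type) should give the 4-alkoxy-2-pyranone, as known for the methyl ether.

Step 12
Reactants: 17 benzyl 6,8-bis(benzyloxy)-4-[2,4-bis(benzyloxy)-6-chlorobenzoyl]-3-[(benzyloxy)methoxy]-1-hydroxy-3-methyl-3,4-dihydronaphthalene-2-carboxylate; 19 4-(benzyloxy)-6-methyl-2H-pyran-2-one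
Product: 22 benzyl 6,8-bis(benzyloxy)-4-{2,4-bis(benzyloxy)-6-[(4-(benzyloxy)-2-oxo-2H-pyran-6-yl)methyl]benzoyl}-3-[(benzyloxy)methoxy]-1-hydroxy-3-methyl-3,4-dihydronaphthalene-2-carboxylate, via lithiated pyranone 20 (not isolated), via pyranonylmethylzinc chloride 21 (not isolated)
Conditions: 19, LiN(i-Pr)2, THF, −78 °C; ZnCl2, −78 to 0 °C; then 17, Pd(OAc)2 (5 mol%), SPhos (2-dicyclohexylphosphino-2′,6′-dimethoxybiphenyl, 10 mol%), THF, 50 °C (3 equiv of 21)
Reagents that add atoms: none
Why: Lateral deprotonation of the 6-methyl group of the 4-alkoxypyranone and transmetalation to zinc give a benzylic-type organozinc that tolerates ketone, ester and acetal groups, and Negishi coupling at the aryl chloride (oxidative addition helped by the ortho acyl group and the biarylphosphine) should install the pyranonylmethyl arm under neutral conditions without touching C3 or C4.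

Step 13
Reactants: 22 benzyl 6,8-bis(benzyloxy)-4-{2,4-bis(benzyloxy)-6-[(4-(benzyloxy)-2-oxo-2H-pyran-6-yl)methyl]benzoyl}-3-[(benzyloxy)methoxy]-1-hydroxy-3-methyl-3,4-dihydronaphthalene-2-carboxylate
Product: 24 (3R,4S)-4-{2,4-dihydroxy-6-[(4-hydroxy-2-oxo-2H-pyran-6-yl)methyl]benzoyl}-3,6,8-trihydroxy-3-methyl-3,4-dihydronaphthalen-1(2H)-one, via β-keto acid 23 (not isolated)
Conditions: H2 (1 atm), Pd/C (10%), EtOAc–MeOH, rt; then 40 °C
Reagents that add atoms: none
Why: Hydrogenolysis should cleave the five aryl and pyranone benzyl ethers, the benzyl ester and the benzyloxymethyl acetal (the hemiacetal loses formaldehyde) under neutral conditions that spare the tertiary β-hydroxy ketone, and the freed β-keto acid should decarboxylate on gentle warming to the C2 methylene; C3 is untouched and C4 stays in its preferred configuration, now supported by the O–H···O=C1′ hydrogen bond.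

Compound list
1 | (R)-mevalonolactone, (4R)-4-hydroxy-4-methyloxan-2-one | C[C@@]1(O)CCOC(=O)C1 | starting material
2 | (4R)-4-[(benzyloxy)methoxy]-4-methyloxan-2-one | C[C@@]1(OCOCc2ccccc2)CCOC(=O)C1 | intermediate
3 | 5-chlororesorcinol (5-chlorobenzene-1,3-diol) | Oc1cc(O)cc(Cl)c1 | starting material
4 | 1,3-bis(benzyloxy)-5-chlorobenzene | Clc1cc(OCc2ccccc2)cc(OCc2ccccc2)c1 | intermediate
5 | 1,5-bis(benzyloxy)-2-bromo-3-chlorobenzene | Clc1cc(OCc2ccccc2)cc(OCc2ccccc2)c1Br | intermediate
6 | [2,4-bis(benzyloxy)-6-chlorophenyl]lithium (not isolated) | [Li]c1c(Cl)cc(OCc2ccccc2)cc1OCc1ccccc1 | intermediate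
7 | (3R)-1-[2,4-bis(benzyloxy)-6-chlorophenyl]-3-[(benzyloxy)methoxy]-5-hydroxy-3-methylpentan-1-one | C[C@@](CC(=O)c1c(Cl)cc(OCc2ccccc2)cc1OCc1ccccc1)(OCOCc1ccccc1)CCO | intermediate
8 | (3S)-5-[2,4-bis(benzyloxy)-6-chlorophenyl]-3-[(benzyloxy)methoxy]-3-methyl-5-oxopentanoic acid | C[C@@](CC(=O)c1c(Cl)cc(OCc2ccccc2)cc1OCc1ccccc1)(OCOCc1ccccc1)CC(=O)O | intermediate
9 | benzyl (3S)-5-[2,4-bis(benzyloxy)-6-chlorophenyl]-3-[(benzyloxy)methoxy]-3-methyl-5-oxopentanoate | C[C@@](CC(=O)c1c(Cl)cc(OCc2ccccc2)cc1OCc1ccccc1)(OCOCc1ccccc1)CC(=O)OCc1ccccc1 | intermediate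
10 | 1,3-bis(benzyloxy)-5-bromobenzene | Brc1cc(OCc2ccccc2)cc(OCc2ccccc2)c1 | starting material
11 | 2,4-bis(benzyloxy)-6-bromobenzaldehyde | O=Cc1c(Br)cc(OCc2ccccc2)cc1OCc1ccccc1 | intermediate
12 | 2,4-bis(benzyloxy)-6-bromobenzoic acid | OC(=O)c1c(Br)cc(OCc2ccccc2)cc1OCc1ccccc1 | intermediate
13 | 2,4-bis(benzyloxy)-6-bromobenzoyl chloride (not isolated) | ClC(=O)c1c(Br)cc(OCc2ccccc2)cc1OCc1ccccc1 | intermediate
14 | potassium Z-enolate of 9 (not isolated) | C[C@@](/C=C(\[O-])c1c(Cl)cc(OCc2ccccc2)cc1OCc1ccccc1)(OCOCc1ccccc1)CC(=O)OCc1ccccc1.[K+] | intermediate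
15 | benzyl (3R,4Z)-5-[2,4-bis(benzyloxy)-6-bromobenzoyloxy]-5-[2,4-bis(benzyloxy)-6-chlorophenyl]-3-[(benzyloxy)methoxy]-3-methylpent-4-enoate | C[C@@](/C=C(\OC(=O)c1c(Br)cc(OCc2ccccc2)cc1OCc1ccccc1)c1c(Cl)cc(OCc2ccccc2)cc1OCc1ccccc1)(OCOCc1ccccc1)CC(=O)OCc1ccccc1 | intermediate
16 | benzyl 2-[2,4-bis(benzyloxy)-6-bromobenzoyl]-5-[2,4-bis(benzyloxy)-6-chlorophenyl]-3-[(benzyloxy)methoxy]-3-methyl-5-oxopentanoate (C3 as in 15, C2 epimers; present in the flask as its lithium enolates, not isolated) | C[C@@](CC(=O)c1c(Cl)cc(OCc2ccccc2)cc1OCc1ccccc1)(OCOCc1ccccc1)C(C(=O)OCc1ccccc1)C(=O)c1c(Br)cc(OCc2ccccc2)cc1OCc1ccccc1 | intermediate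
17 | benzyl 6,8-bis(benzyloxy)-4-[2,4-bis(benzyloxy)-6-chlorobenzoyl]-3-[(benzyloxy)methoxy]-1-hydroxy-3-methyl-3,4-dihydronaphthalene-2-carboxylate (enol form of the β-keto ester; C3 and C4 as in 24, aroyl trans to methyl) | C[C@@]1(OCOCc2ccccc2)C(C(=O)OCc2ccccc2)=C(O)c2c(OCc3ccccc3)cc(OCc3ccccc3)cc2[C@@H]1C(=O)c1c(Cl)cc(OCc2ccccc2)cc1OCc1ccccc1 | intermediate
18 | 4-hydroxy-6-methyl-2H-pyran-2-one | Cc1cc(O)cc(=O)o1 | starting material
19 | 4-(benzyloxy)-6-methyl-2H-pyran-2-one | Cc1cc(OCc2ccccc2)cc(=O)o1 | intermediate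
20 | 4-(benzyloxy)-6-(lithiomethyl)-2H-pyran-2-one (not isolated) | [Li]Cc1cc(OCc2ccccc2)cc(=O)o1 | intermediate
21 | {[4-(benzyloxy)-2-oxo-2H-pyran-6-yl]methyl}zinc chloride (not isolated) | Cl[Zn]Cc1cc(OCc2ccccc2)cc(=O)o1 | intermediate
22 | benzyl 6,8-bis(benzyloxy)-4-{2,4-bis(benzyloxy)-6-[(4-(benzyloxy)-2-oxo-2H-pyran-6-yl)methyl]benzoyl}-3-[(benzyloxy)methoxy]-1-hydroxy-3-methyl-3,4-dihydronaphthalene-2-carboxylate (C3 and C4 as in 24) | C[C@@]1(OCOCc2ccccc2)C(C(=O)OCc2ccccc2)=C(O)c2c(OCc3ccccc3)cc(OCc3ccccc3)cc2[C@@H]1C(=O)c1c(Cc2cc(OCc3ccccc3)cc(=O)o2)cc(OCc2ccccc2)cc1OCc1ccccc1 | intermediate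
23 | 4-{2,4-dihydroxy-6-[(4-hydroxy-2-oxo-2H-pyran-6-yl)methyl]benzoyl}-3,6,8-trihydroxy-3-methyl-1-oxo-1,2,3,4-tetrahydronaphthalene-2-carboxylic acid (C3 and C4 as in 24, not isolated) | C[C@@]1(O)C(C(=O)O)C(=O)c2c(O)cc(O)cc2[C@@H]1C(=O)c1c(O)cc(O)cc1Cc1cc(O)cc(=O)o1 | intermediate
24 | (3R,4S)-4-{2,4-dihydroxy-6-[(4-hydroxy-2-oxo-2H-pyran-6-yl)methyl]benzoyl}-3,6,8-trihydroxy-3-methyl-3,4-dihydronaphthalen-1(2H)-one | C[C@@]1(O)CC(=O)c2c(O)cc(O)cc2[C@@H]1C(=O)c1c(O)cc(O)cc1Cc1cc(O)cc(=O)o1 | target

Total step count: 13.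
Longest linear sequence: 9 steps (steps 2, 3, 4, 5, 6, 9, 10, 12 and 13, from 3 to 24).

Steps most likely to fail

Step 10. The cascade may stall after the acyl shift, or the C3 alkoxy group may be lost by β-elimination from the C4 enolate (ending in aromatisation of ring B) before or after ring closure at 50 °C. The fallback uncouples the two bond formations and moves the arylation to neutral conditions. It sets out from 15 and comes back at 17. Compound 15 is treated with LiN(SiMe3)2 alone at −78 °C and quenched to give 16, which is converted with Me3SiOTf and Et3N into the bis(trimethylsilyl) enol ether of 16 F1. F1 is cyclised with Pd(OAc)2, P(t-Bu)3 and Bu3SnF in toluene, an arylation of the tin enolate formed in situ from a silyl enol ether, and aqueous work-up returns 17.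

Step 12. Oxidative addition and transmetalation at the hindered, electron-rich aryl chloride may be slow, and the organozinc may be consumed by the enolic proton of 17, so that the chloride survives. The fallback reverses the polarity of the coupling. It sets out from 17 and 19 and comes back at 22. Compound 17 is borylated (bis(pinacolato)diboron, Pd(OAc)2, 2-dicyclohexylphosphino-2′,4′,6′-triisopropylbiphenyl, KOAc, dioxane) to the aryl pinacol boronate F2. Compound 19 is brominated at the methyl group (LiN(i-Pr)2, −78 °C, then CBr4) to 4-(benzyloxy)-6-(bromomethyl)-2H-pyran-2-one F3. Suzuki–Miyaura coupling of F2 and F3 with PdCl2(dppf) ([1,1′-bis(diphenylphosphino)ferrocene]dichloropalladium) and K3PO4 in THF–H2O at 40 °C should give 22.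

Step 9. Acylation of the potassium enolate at carbon (C4) instead of oxygen, or erosion of the Z geometry, would give material that cannot undergo the acyl shift. The fallback bypasses the enol ester. It sets out from 9 and 12 and comes back at 17 by way of 16. Acid 12 is converted with 1,1′-carbonyldiimidazole into 2,4-bis(benzyloxy)-6-bromobenzoyl imidazolide F4. Compound 9 is converted with LiN(i-Pr)2 (2.2 equiv, THF, −78 °C) into its ketone/ester bis-enolate, whose more reactive ester enolate should be acylated at C2 by F4 (intermolecular Claisen condensation) to give 16. Compound 16 is then cyclised to 17 with LiN(SiMe3)2, Pd2(dba)3 and Xantphos as in the second phase of step 10.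

Further compounds
F1 | step 10 | bis(trimethylsilyl) enol ether of 16, benzyl 2-{[2,4-bis(benzyloxy)-6-bromophenyl](trimethylsilyloxy)methylidene}-5-[2,4-bis(benzyloxy)-6-chlorophenyl]-3-[(benzyloxy)methoxy]-3-methyl-5-(trimethylsilyloxy)pent-4-enoate | C[C@@](/C=C(\O[Si](C)(C)C)c1c(Cl)cc(OCc2ccccc2)cc1OCc1ccccc1)(OCOCc1ccccc1)C(C(=O)OCc1ccccc1)=C(O[Si](C)(C)C)c1c(Br)cc(OCc2ccccc2)cc1OCc1ccccc1
F2 | step 12 | benzyl 6,8-bis(benzyloxy)-4-[2,4-bis(benzyloxy)-6-(4,4,5,5-tetramethyl-1,3,2-dioxaborolan-2-yl)benzoyl]-3-[(benzyloxy)methoxy]-1-hydroxy-3-methyl-3,4-dihydronaphthalene-2-carboxylate | C[C@@]1(OCOCc2ccccc2)C(C(=O)OCc2ccccc2)=C(O)c2c(OCc3ccccc3)cc(OCc3ccccc3)cc2[C@@H]1C(=O)c1c(B2OC(C)(C)C(C)(C)O2)cc(OCc2ccccc2)cc1OCc1ccccc1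
F3 | step 12 | 4-(benzyloxy)-6-(bromomethyl)-2H-pyran-2-one | BrCc1cc(OCc2ccccc2)cc(=O)o1
F4 | step 9 | 2,4-bis(benzyloxy)-6-bromobenzoyl imidazolide | O=C(n1ccnc1)c1c(Br)cc(OCc2ccccc2)cc1OCc1ccccc1
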